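**Retrosynthetic overview**

1. Target 28 ⇒ alkenylstannane 19 + bromodienamide 27 (Stille coupling, lower triene); the enamide C–N bond ⇒ iodoenone 10 + trienamide 16 (Goldberg coupling).
2. Epoxyquinol core 9 ⇒ 3-alkynyloxepine 6 + O2 in one operation: 6π ring contraction of the oxepine to its arene oxide, [4+2] addition of singlet oxygen, chiral-base Kornblum–DeLaMare rearrangement.
3. Oxepine 6 ⇒ 2-methoxy-3,4-dihydro-2H-pyran 1 + CHBr3 + silylacetylene 4: one-carbon enlargement of the pyran (six to seven); the bromoform carbon becomes the carbinol carbon and the pyran oxygen the epoxide oxygen.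
4. Enabling feature (core numbered as 7-oxabicyclo[4.1.0]hept-3-en-2-one): the cis-fused oxirane on C-1/C-6, flanked 1,4 by the C-2 carbonyl and the C-5 tertiary carbinol (anti to the oxirane) across the C-3=C-4 alkene. This is an oxepine (O-1 between sp2 C-2 and C-7, diene C-3 to C-6) that has closed its C-2–C-7 bond and taken up O2 across C-3/C-6.
5. Ring order: pyran (bought) → oxepine (steps 1–3) → carbocycle, oxirane and peroxide bridge together (step 4, bridge opened in the same operation); the cyclopentenone ring is bought (25).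

Key step: step 4

Remark 1: racemic compounds whose relative configuration matters (7, 8) are written with both enantiomers in one SMILES, joined by a dot; the first is the one that leads to 9.
Remark 2: the potassium salt of glutaconaldehyde (20) is taken as a purchasable compound; otherwise it is one operation from pyridine–sulfur trioxide and KOH.

**Route**

Step 1
Reactants: 1 2-methoxy-3,4-dihydro-2H-pyran
Product: 3 6-bromo-2-methoxy-2,3-dihydrooxepine (racemic), via dibromocyclopropane 2 (not isolated)
Conditions: CHBr3, KOtBu, pentane, −20 → 0 °C; filter; then quinoline, toluene, 80 °C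
Reagents that add atoms: bromoform BrC(Br)Br
Why: Dibromocarbene adds to the electron-rich enol ether C=C (Doering–Hoffmann cyclopropanation) and the gem-dibromocyclopropane of 2, pushed by the ring oxygen, should open with loss of the endo bromide to an oxocarbenium–allyl cation that loses a proton to quinoline, the known dihalocarbene ring enlargement of dihydropyrans to 2,3-dihydrooxepines; the acetal carbon is the only stereocentre and is destroyed in step 3.

Step 2
Reactants: 3 6-bromo-2-methoxy-2,3-dihydrooxepine; 4 ethynyltri(propan-2-yl)silane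
Product: 5 2-methoxy-6-{[tri(propan-2-yl)silyl]ethynyl}-2,3-dihydrooxepine (racemic)
Conditions: PdCl2(PPh3)2 (3 mol %), CuI (6 mol %), i-Pr2NH, THF, 50 °C
Reagents that add atoms: none
Why: Sonogashira coupling of an alkenyl bromide with a terminal alkyne, run in amine so that the acetal and the dienol ether never meet acid; no stereocentre is formed.

Step 3
Reactants: 5 2-methoxy-6-{[tri(propan-2-yl)silyl]ethynyl}-2,3-dihydrooxepine
Product: 6 3-{[tri(propan-2-yl)silyl]ethynyl}oxepine
Conditions: KOtBu (3 equiv), 18-crown-6 (cat.), THF, 0 °C → rt; work-up and storage over K2CO3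
Reagents that add atoms: none
Why: E1cB-type elimination in which tert-butoxide removes a proton from C-3 (pentadienylic to the C-4 to C-7 diene) and the anion expels the acetal methoxide, the base-induced loss of alcohol by which unsaturated acetals are turned into alkoxydienes; the product has no sp3 hydrogen left and is kept basic because its arene oxide tautomer is acid-labile.

Step 4
Reactants: 6 3-{[tri(propan-2-yl)silyl]ethynyl}oxepine
Product: 9 (1R,5R,6S)-5-hydroxy-5-{[tri(propan-2-yl)silyl]ethynyl}-7-oxabicyclo[4.1.0]hept-3-en-2-one, via arene oxide 7 (not isolated), via epoxy endoperoxide 8 (not isolated)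
Conditions: O2, tetraphenylporphyrin (metal-free, 1 mol %), white LED, CH2Cl2, −78 °C; argon purge; then 9-O-acetylcupreine (10 mol %), −78 → −20 °C, stopped near half conversion of 8
Reagents that add atoms: dioxygen O=O
Why: Proposed new method: a cinchona-base Kornblum–DeLaMare rearrangement used as a kinetic resolution of a racemic endoperoxide with a single bridgehead hydrogen is not established; the closest known reaction type is the desymmetrisation of meso bicyclic endoperoxides by the same catalysts, and the transfer is reasonable because H-4 of one enantiomer of 8 and H-4 of the other stand in the same mirror-image relation as the two enantiotopic bridgehead hydrogens that these catalysts already tell apart. Mechanism: oxepine 6 closes thermally by disrotatory 6π electrocyclisation between C-2 and C-7 (oxepine–benzene oxide valence tautomerism, the oxide favoured at low temperature), singlet oxygen adds [4+2] to the cyclohexadiene of 7 as it does to benzene oxide itself, and the amine removes the bridgehead hydrogen of 8 with heterolysis of the O–O bond. Ring closures: the carbocycle and the oxirane form together in the 6π disrotatory closure, and the peroxide bridge forms by a suprafacial [4+2] cycloaddition that the rearrangement then opens. Stereocentres: the oxirane is cis-fused by necessity, oxygen should add to the diene face anti to the oxirane oxygen (steric and lone-pair repulsion) and so place the tertiary hydroxyl anti to the epoxide, and the absolute configuration is chosen by the catalyst, which should convert only the enantiomer of 8 written first (the quinidine-derived pseudoenantiomer is the first variable if the sense proves opposite). Selectivities needed: dioxygen must take the ring diene of 7 and not the silylalkyne or the triene of 6, which the inertness of alkynes to singlet oxygen and the locked s-cis diene of the oxide tautomer should secure, and the base has only one bridgehead hydrogen to remove, so the ketone can form only at C-2 and the hydroxyl only on the alkynyl-bearing carbon.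

Step 5
Reactants: 9 (1R,5R,6S)-5-hydroxy-5-{[tri(propan-2-yl)silyl]ethynyl}-7-oxabicyclo[4.1.0]hept-3-en-2-one
Product: 10 (1R,5R,6S)-5-hydroxy-3-iodo-5-{[tri(propan-2-yl)silyl]ethynyl}-7-oxabicyclo[4.1.0]hept-3-en-2-one
Conditions: I2 (2 equiv), pyridine/CH2Cl2 1:1, 0 °C → rt
Reagents that add atoms: iodine II
Why: α-Iodination of an enone by iodine–pyridine (conjugate addition of pyridine, iodination of the enolate, E1cB loss of pyridine), a reaction that tolerates a quaternary γ-carbon and leaves the three stereocentres untouched.

Step 6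
Reactants: 11 4-methylpentanal; 12 (triphenyl-λ5-phosphanylidene)acetaldehyde
Product: 13 (2E)-6-methylhept-2-enal
Conditions: toluene, 80 °C
Reagents that add atoms: none
Why: Wittig reaction of a stabilised ylide, which should give the E enal; the saturated aldehyde is kept in slight excess so that the product is not homologated again.

Step 7
Reactants: 13 (2E)-6-methylhept-2-enal; 14 ethyl (2E)-4-(diethoxyphosphoryl)but-2-enoate
Product: 15 ethyl (2E,4E,6E)-10-methylundeca-2,4,6-trienoate
Conditions: LiN(SiMe3)2, THF, −78 → 0 °C
Reagents that add atoms: none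
Why: Vinylogous Horner–Wadsworth–Emmons olefination, the anion reacting at the carbon that bears phosphorus to form the new E double bond while the crotonate geometry is kept.

Step 8
Reactants: 15 ethyl (2E,4E,6E)-10-methylundeca-2,4,6-trienoate
Product: 16 (2E,4E,6E)-10-methylundeca-2,4,6-trienamide
Conditions: AlMe3, NH4Cl, toluene, 0 → 50 °C; then aqueous potassium sodium tartrate
Reagents that add atoms: ammonium chloride [NH4+].[Cl-]
Why: Weinreb aminolysis of an ester by an aluminium amide made in the flask, which should attack the ester carbonyl and not the triene.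

Step 9
Reactants: 10 (1R,5R,6S)-5-hydroxy-3-iodo-5-{[tri(propan-2-yl)silyl]ethynyl}-7-oxabicyclo[4.1.0]hept-3-en-2-one; 16 (2E,4E,6E)-10-methylundeca-2,4,6-trienamide
Product: 17 (2E,4E,6E)-N-[(1R,5R,6S)-5-hydroxy-2-oxo-5-{[tri(propan-2-yl)silyl]ethynyl}-7-oxabicyclo[4.1.0]hept-3-en-3-yl]-10-methylundeca-2,4,6-trienamide
Conditions: CuI (10 mol %), N,N'-dimethylethylenediamine (20 mol %), Cs2CO3 (1.5 equiv), THF, 50 °C
Reagents that add atoms: none
Why: Goldberg-type copper-catalysed C–N coupling of an alkenyl iodide with a primary amide, which keeps the position of the double bond and does not touch the stereocentres.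

Step 10
Reactants: 17 (the silylalkyne enamide of step 9)
Product: 18 (2E,4E,6E)-N-[(1R,5R,6S)-5-ethynyl-5-hydroxy-2-oxo-7-oxabicyclo[4.1.0]hept-3-en-3-yl]-10-methylundeca-2,4,6-trienamide
Conditions: Bu4NF (1.2 equiv), AcOH (1.3 equiv), THF, 0 °C → rt
Reagents that add atoms: none
Why: Fluoride-induced cleavage of the alkynyl C–Si bond, buffered with acetic acid so that the tertiary alkoxide anti to the oxirane (a Payne-rearrangement risk) and the epoxy ketone never meet free base.

Step 11
Reactants: 18 (the terminal alkyne of step 10)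
Product: 19 (2E,4E,6E)-N-[(1R,5R,6S)-5-hydroxy-2-oxo-5-[(E)-2-(tributylstannyl)ethenyl]-7-oxabicyclo[4.1.0]hept-3-en-3-yl]-10-methylundeca-2,4,6-trienamide
Conditions: Bu3SnH (1.1 equiv, slow addition), PdCl2(PPh3)2 (2 mol %), THF, 0 °C
Reagents that add atoms: tributyltin hydride CCCC[SnH](CCCC)CCCC
Why: Palladium-catalysed hydrostannylation of a terminal alkyne, a syn addition that should give the E alkene with tin on the terminal carbon because the fully substituted carbinol carbon blocks the internal position, the alkyne being expected to react well before the enone.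

Step 12
Reactants: 20 potassium (1E,3E)-5-oxopenta-1,3-dien-1-olate (glutaconaldehyde potassium salt)
Product: 21 (2E,4E)-5-bromopenta-2,4-dienal
Conditions: PPh3, Br2, CH2Cl2, 0 °C; then 20, 0 °C → rt
Reagents that add atoms: bromine BrBr (delivered as Ph3PBr2)
Why: Bromodeoxygenation of the enolate oxygen by dibromotriphenylphosphorane (oxyphosphonium formation, then addition–elimination of bromide), the known route from glutaconaldehyde salts to ω-bromodienals, the E,E isomer being the thermodynamic one.

Step 13
Reactants: 21 (2E,4E)-5-bromopenta-2,4-dienal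
Product: 22 (2E,4E)-5-bromopenta-2,4-dienoic acid
Conditions: NaClO2, NaH2PO4, 2-methylbut-2-ene, t-BuOH/H2O, 0 °C → rt
Reagents that add atoms: sodium chlorite [Na+].[O-]Cl=O
Why: Pinnick oxidation, which should take the aldehyde to the acid without touching the bromodiene because the scavenger alkene removes hypochlorous acid.

Step 14
Reactants: 22 (2E,4E)-5-bromopenta-2,4-dienoic acid
Product: 24 (2E,4E)-5-bromopenta-2,4-dienamide, via mixed anhydride 23 (not isolated)
Conditions: i-BuOCOCl, N-methylmorpholine, THF, −15 °C; then NH3 (0.5 M in dioxane), −15 → 0 °C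
Reagents that add atoms: ammonia N; isobutyl chloroformate CC(C)COC(Cl)=O (atoms only in 23)
Why: Mixed carbonic anhydride activation and aminolysis at the acyl carbonyl, at a temperature where ammonia should neither add to the dienoate nor displace the vinylic bromide.

Step 15
Reactants: 25 cyclopentane-1,3-dione
Product: 26 2-diazocyclopentane-1,3-dione
Conditions: 4-acetamidobenzenesulfonyl azide, Et3N, MeCN, 0 °C → rt
Reagents that add atoms: 4-acetamidobenzenesulfonyl azide CC(=O)Nc1ccc(cc1)S(=O)(=O)N=[N+]=[N-]
Why: Regitz diazo transfer to the doubly activated methylene.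

Step 16
Reactants: 24 (2E,4E)-5-bromopenta-2,4-dienamide; 26 2-diazocyclopentane-1,3-dione
Product: 27 (2E,4E)-5-bromo-N-(2-hydroxy-5-oxocyclopent-1-en-1-yl)penta-2,4-dienamide
Conditions: Rh2(OAc)4 (2 mol %), 1,2-dichloroethane, 80 °C, slow addition of 26
Reagents that add atoms: none
Why: Rhodium-carbenoid N–H insertion of an acceptor/acceptor diazo compound into a primary amide, the electrophilic carbenoid being expected to prefer the amide nitrogen to the electron-poor bromodiene, after which the product tautomerises to the enol.

Step 17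
Reactants: 19 (the alkenylstannane of step 11); 27 (2E,4E)-5-bromo-N-(2-hydroxy-5-oxocyclopent-1-en-1-yl)penta-2,4-dienamide
Product: 28 (2E,4E,6E)-N-[(1R,5S,6S)-5-hydroxy-5-{(1E,3E,5E)-7-[(2-hydroxy-5-oxocyclopent-1-en-1-yl)amino]-7-oxohepta-1,3,5-trien-1-yl}-2-oxo-7-oxabicyclo[4.1.0]hept-3-en-3-yl]-10-methylundeca-2,4,6-trienamide (the target)
Conditions: PdCl2(MeCN)2 (5 mol %), DMF, rt, dark
Reagents that add atoms: none
Why: Stille coupling of an alkenylstannane with an alkenyl bromide with retention of both double-bond geometries, under neutral conditions that the epoxyquinol, the free enol and both polyene amides should tolerate.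

**Compound list**

1 | 2-methoxy-3,4-dihydro-2H-pyran (racemic) | COC1CCC=CO1 | starting material
2 | 7,7-dibromo-3-methoxy-2-oxabicyclo[4.1.0]heptane (cis-fused, racemic, both acetal epimers) | COC1CCC2C(O1)C2(Br)Br | intermediate
3 | 6-bromo-2-methoxy-2,3-dihydrooxepine (racemic) | COC1CC=CC(Br)=CO1 | intermediate
4 | ethynyltri(propan-2-yl)silane | C#C[Si](C(C)C)(C(C)C)C(C)C | starting material
5 | 2-methoxy-6-{[tri(propan-2-yl)silyl]ethynyl}-2,3-dihydrooxepine (racemic) | COC1CC=CC(C#C[Si](C(C)C)(C(C)C)C(C)C)=CO1 | intermediate
6 | 3-{[tri(propan-2-yl)silyl]ethynyl}oxepine (in equilibrium with 7) | CC(C)[Si](C(C)C)(C(C)C)C#CC1=COC=CC=C1 | intermediate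
7 | 2-{[tri(propan-2-yl)silyl]ethynyl}-7-oxabicyclo[4.1.0]hepta-2,4-diene (arene oxide, cis-fused, enantiomers interconverting through 6) | CC(C)[Si](C(C)C)(C(C)C)C#CC1=CC=C[C@@H]2O[C@H]12.CC(C)[Si](C(C)C)(C(C)C)C#CC1=CC=C[C@H]2O[C@@H]12 | intermediate
8 | 7,8-epoxy-1-{[tri(propan-2-yl)silyl]ethynyl}-2,3-dioxabicyclo[2.2.2]oct-5-ene, oxirane oxygen anti to the peroxide bridge (racemic) | C1=C[C@]2(C#C[Si](C(C)C)(C(C)C)C(C)C)OO[C@H]1[C@@H]1O[C@@H]12.C1=C[C@@]2(C#C[Si](C(C)C)(C(C)C)C(C)C)OO[C@@H]1[C@H]1O[C@H]12 | intermediate
9 | (1R,5R,6S)-5-hydroxy-5-{[tri(propan-2-yl)silyl]ethynyl}-7-oxabicyclo[4.1.0]hept-3-en-2-one (hydroxyl anti to the oxirane) | C1=C[C@@](O)(C#C[Si](C(C)C)(C(C)C)C(C)C)[C@H]2O[C@H]2C1=O | intermediate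
10 | (1R,5R,6S)-5-hydroxy-3-iodo-5-{[tri(propan-2-yl)silyl]ethynyl}-7-oxabicyclo[4.1.0]hept-3-en-2-one | IC1=C[C@@](O)(C#C[Si](C(C)C)(C(C)C)C(C)C)[C@H]2O[C@H]2C1=O | intermediate
11 | 4-methylpentanal | CC(C)CCC=O | starting material
12 | (triphenyl-λ5-phosphanylidene)acetaldehyde | O=CC=P(c1ccccc1)(c1ccccc1)c1ccccc1 | starting material
13 | (2E)-6-methylhept-2-enal | CC(C)CC/C=C/C=O | intermediate
14 | ethyl (2E)-4-(diethoxyphosphoryl)but-2-enoate | CCOC(=O)/C=C/CP(=O)(OCC)OCC | starting material
15 | ethyl (2E,4E,6E)-10-methylundeca-2,4,6-trienoate | CC(C)CC/C=C/C=C/C=C/C(=O)OCC | intermediate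
16 | (2E,4E,6E)-10-methylundeca-2,4,6-trienamide | CC(C)CC/C=C/C=C/C=C/C(N)=O | intermediate
17 | (2E,4E,6E)-N-[(1R,5R,6S)-5-hydroxy-2-oxo-5-{[tri(propan-2-yl)silyl]ethynyl}-7-oxabicyclo[4.1.0]hept-3-en-3-yl]-10-methylundeca-2,4,6-trienamide | CC(C)CC/C=C/C=C/C=C/C(=O)NC1=C[C@@](O)(C#C[Si](C(C)C)(C(C)C)C(C)C)[C@H]2O[C@H]2C1=O | intermediate
18 | (2E,4E,6E)-N-[(1R,5R,6S)-5-ethynyl-5-hydroxy-2-oxo-7-oxabicyclo[4.1.0]hept-3-en-3-yl]-10-methylundeca-2,4,6-trienamide | CC(C)CC/C=C/C=C/C=C/C(=O)NC1=C[C@@](O)(C#C)[C@H]2O[C@H]2C1=O | intermediate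
19 | (2E,4E,6E)-N-[(1R,5R,6S)-5-hydroxy-2-oxo-5-[(E)-2-(tributylstannyl)ethenyl]-7-oxabicyclo[4.1.0]hept-3-en-3-yl]-10-methylundeca-2,4,6-trienamide | CC(C)CC/C=C/C=C/C=C/C(=O)NC1=C[C@@](O)(/C=C/[Sn](CCCC)(CCCC)CCCC)[C@H]2O[C@H]2C1=O | intermediate
20 | potassium (1E,3E)-5-oxopenta-1,3-dien-1-olate | [K+].[O-]/C=C/C=C/C=O | starting material
21 | (2E,4E)-5-bromopenta-2,4-dienal | Br/C=C/C=C/C=O | intermediate
22 | (2E,4E)-5-bromopenta-2,4-dienoic acid | Br/C=C/C=C/C(O)=O | intermediate
23 | (2E,4E)-5-bromopenta-2,4-dienoic 2-methylpropyl carbonic anhydride | Br/C=C/C=C/C(=O)OC(=O)OCC(C)C | intermediate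
24 | (2E,4E)-5-bromopenta-2,4-dienamide | Br/C=C/C=C/C(N)=O | intermediate
25 | cyclopentane-1,3-dione | O=C1CCC(=O)C1 | starting material
26 | 2-diazocyclopentane-1,3-dione | [N-]=[N+]=C1C(=O)CCC1=O | intermediate
27 | (2E,4E)-5-bromo-N-(2-hydroxy-5-oxocyclopent-1-en-1-yl)penta-2,4-dienamide | Br/C=C/C=C/C(=O)NC1=C(O)CCC1=O | intermediate
28 | (2E,4E,6E)-N-[(1R,5S,6S)-5-hydroxy-5-{(1E,3E,5E)-7-[(2-hydroxy-5-oxocyclopent-1-en-1-yl)amino]-7-oxohepta-1,3,5-trien-1-yl}-2-oxo-7-oxabicyclo[4.1.0]hept-3-en-3-yl]-10-methylundeca-2,4,6-trienamide | CC(C)CC/C=C/C=C/C=C/C(=O)NC1=C[C@@](O)(/C=C/C=C/C=C/C(=O)NC2=C(O)CCC2=O)[C@H]2O[C@H]2C1=O | target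

**Step count and risks**

Total step count: 17. Longest linear sequence: 9 steps (steps 1, 2, 3, 4, 5, 9, 10, 11, 17, from 1).

The three steps most likely to fail:

1. Step 4 (bears the label). What may go wrong: too small a rate difference between the two enantiomers of the endoperoxide in the base-induced proton removal, so that the resolution is poor; acid-catalysed aromatisation of the arene oxide before oxygen is taken up; thermal isomerisation of the endoperoxide to a bis-epoxide before the base acts. Fallback with known chemistry: it sets out from 6. Photooxygenation as in step 4 is followed by triethylamine (the ordinary achiral Kornblum–DeLaMare rearrangement), which should take all of 8 to the racemic hydroxy enone F1. F1 is then resolved by preparative chromatography on a cellulose tris(3,5-dimethylphenylcarbamate) phase, and the (1R,5R,6S) enantiomer is 9, where the route is rejoined.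

2. Step 3. What may go wrong: base-induced migration of the double bonds of 5 without loss of methoxide, or aromatisation of the oxepine/arene oxide pair by adventitious acid during work-up. Fallback: it sets out from 5 and changes the bond that is activated, from the C–H bond to the acetal C–O bond. Me3SiOTf with excess i-Pr2NEt in CH2Cl2 at −78 °C should ionise the acetal to the cyclic oxocarbenium ion, which loses the C-3 proton to the amine (the known conversion of acetals into enol ethers). This gives 6 directly; no new compound is made (F0).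

3. Step 9. What may go wrong: degradation of the epoxy alcohol by carbonate at 50 °C (Payne-type oxirane migration through the tertiary alkoxide, which stands anti to the oxirane), and reductive loss of iodine faster than C–N coupling. Fallback: it sets out from 10 and builds the amide by acylation instead of by coupling. Copper-catalysed azidation at room temperature (NaN3, CuI, sodium ascorbate, N,N'-dimethylethylenediamine, EtOH/H2O) should give the azido enone F2. Staudinger reduction (PMe3, THF/H2O, 0 °C) should then give the amino enone F3. In parallel, ester 15 is saponified (LiOH, THF/H2O) to (2E,4E,6E)-10-methylundeca-2,4,6-trienoic acid F4 and converted with oxalyl chloride and catalytic DMF into the acid chloride F5. Acylation of F3 with F5 (pyridine, CH2Cl2, 0 °C) gives 17, where the route is rejoined.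

**Further compounds**

F1 | step 4 | racemic 5-hydroxy-5-{[tri(propan-2-yl)silyl]ethynyl}-7-oxabicyclo[4.1.0]hept-3-en-2-one, hydroxyl anti to the oxirane | C1=C[C@@](O)(C#C[Si](C(C)C)(C(C)C)C(C)C)[C@H]2O[C@H]2C1=O.C1=C[C@](O)(C#C[Si](C(C)C)(C(C)C)C(C)C)[C@@H]2O[C@@H]2C1=O
F0 | step 3 | none | none
F2 | step 9 | (1R,5R,6S)-3-azido-5-hydroxy-5-{[tri(propan-2-yl)silyl]ethynyl}-7-oxabicyclo[4.1.0]hept-3-en-2-one | [N-]=[N+]=NC1=C[C@@](O)(C#C[Si](C(C)C)(C(C)C)C(C)C)[C@H]2O[C@H]2C1=O
F3 | step 9 | (1R,5R,6S)-3-amino-5-hydroxy-5-{[tri(propan-2-yl)silyl]ethynyl}-7-oxabicyclo[4.1.0]hept-3-en-2-one | NC1=C[C@@](O)(C#C[Si](C(C)C)(C(C)C)C(C)C)[C@H]2O[C@H]2C1=O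
F4 | step 9 | (2E,4E,6E)-10-methylundeca-2,4,6-trienoic acid | CC(C)CC/C=C/C=C/C=C/C(O)=O
F5 | step 9 | (2E,4E,6E)-10-methylundeca-2,4,6-trienoyl chloride | CC(C)CC/C=C/C=C/C=C/C(Cl)=O
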